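**Strategy.** Rings: A monophenol, B meta-phenylene, C catechol, D para-phenylene. The 19-membered ring is opened at the C(sp2)–C(sp3) bond between C4 of ring D and its benzylic CH2. Both carbons are innately nucleophilic. Ring-D C4 lies para to the diaryl ether oxygen. The CH2 is the terminal carbon of a ring-A styrene whose vinyl group stands para to the ring-A oxygen. Polarity is reversed at ring D by a bromide. In one operation 9-BBN hydroborates the vinyl group of open-chain bromo-styrene 9, and an intramolecular B-alkyl Suzuki–Miyaura coupling closes the macrocycle, giving the saturated bridge directly. The same tactic joins rings B and C; Chan–Lam couplings make both diaryl ethers.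

Key step: step 5

Assumption: the target has no stereocentre and the macrocycle is taken as conformationally mobile, so no stereocontrol is needed; 2-methoxy-5-vinylphenol (5) is taken as a catalogue compound, stored cold with an inhibitor.

Step 1
Reactants: 1 3-hydroxy-4,5-dimethoxybenzaldehyde; 2 4-bromophenylboronic acid
Product: 3 3-(4-bromophenoxy)-4,5-dimethoxybenzaldehyde
Conditions: 2 (2 equiv), Cu(OAc)2 (20 mol %), pyridine (5 equiv), 4 Å MS, O2 (1 atm), CH2Cl2, rt
Reagents that add atoms: none
Why: The Chan–Lam–Evans oxidative O-arylation runs at room temperature and should leave the C–Br bond and the aldehyde untouched, which a thermal Ullmann coupling would not guarantee.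

Step 2
Reactants: 3 3-(4-bromophenoxy)-4,5-dimethoxybenzaldehyde
Product: 4 1-(4-bromophenoxy)-2,3-dimethoxy-5-vinylbenzene
Conditions: MePPh3Br (1.3 equiv), KOtBu (1.25 equiv), THF, 0 °C to rt
Reagents that add atoms: methyltriphenylphosphonium bromide, C[P+](c1ccccc1)(c1ccccc1)c1ccccc1.[Br-]
Why: Wittig methylenation of a non-enolisable aryl aldehyde is fast at 0 °C, and the alkoxide base avoids the halogen–metal exchange at the aryl bromide that an organolithium base could cause.

Step 3
Reactants: 5 2-methoxy-5-vinylphenol; 6 3-iodophenylboronic acid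
Product: 7 2-(3-iodophenoxy)-1-methoxy-4-vinylbenzene
Conditions: 6 (2 equiv), Cu(OAc)2 (20 mol %), pyridine (5 equiv), 4 Å MS, O2 (1 atm), CH2Cl2, rt
Reagents that add atoms: none
Why: In this Chan–Lam–Evans coupling of a guaiacol-type phenol the C–I bond should be inert at room temperature, and the vinyl group is meta to the phenol, so no quinone methide can form.

Step 4
Reactants: 4 1-(4-bromophenoxy)-2,3-dimethoxy-5-vinylbenzene; 7 2-(3-iodophenoxy)-1-methoxy-4-vinylbenzene
Product: 9 1-(4-bromophenoxy)-2,3-dimethoxy-5-{2-[3-(2-methoxy-5-vinylphenoxy)phenyl]ethyl}benzene (open-chain bromo-styrene), via ring-C B-alkyl-9-BBN borane 8 (not isolated)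
Conditions: 4, 9-BBN (1.05 equiv), THF, 0 °C to rt; H2O; then 7 (1.05 equiv), Pd(dppf)Cl2 (5 mol %), AsPh3 (5 mol %), Cs2CO3 (2 equiv), DMF–THF–H2O, rt
Reagents that add atoms: 9-BBN, B1C2CCCC1CCC2 (its boron unit stands only in intermediate 8; product 9 keeps one hydrogen of it)
Why: Hydroboration puts boron on the terminal carbon of 4, water destroys left-over B–H before 7 is added, and the B-alkyl Suzuki–Miyaura coupling should occur at the C–I bond of 7, because oxidative addition to an aryl iodide at room temperature is much faster than to the electron-rich ring-D bromide and than Heck insertion of the vinyl group.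

Step 5
Reactants: 9 open-chain bromo-styrene
Product: 11 macrocyclic tri-O-methyl ether of the target, via ring-A B-alkyl-9-BBN borane 10 (not isolated)
Conditions: 9-BBN (1.5 equiv), THF, rt; H2O; then slow addition (syringe pump) to Pd(dppf)Cl2 (15 mol %), AsPh3 (15 mol %), Cs2CO3 (3 equiv), DMF–THF–H2O, 60 °C, final concentration about 1 mM
Reagents that add atoms: 9-BBN, B1C2CCCC1CCC2 (its boron unit stands only in intermediate 10; product 11 keeps one hydrogen of it)
Why: 9-BBN adds to the only alkene of 9 and should place boron on the terminal carbon for steric reasons, a preference reinforced by the para-methoxy group of ring A, to give primary borane 10. Base turns 10 into its borate, zerovalent palladium inserts into the ring-D C–Br bond, intramolecular transmetalation gives a 20-membered palladacycle, and reductive elimination forms the bond between ring-D C4 and the terminal CH2. The closest known reaction type is the hydroboration/B-alkyl Suzuki–Miyaura macrocyclisation of ω-alkenyl aryl halides. One ring is closed, the 19-membered ring (shortest path through rings A, B, C and D), by end-to-end closure of the open chain at its two termini, and no stereocentre is created. The step needs ring closure to win over oligomerisation, which is secured by slow addition of 10 into the hot catalyst solution and by the two bent diaryl ether hinges and the flexible B–C ethano bridge that let the termini meet without strain. It also needs reductive elimination to win over β-hydride elimination, which the wide bite angle of dppf secures, while site selectivity is no issue because 10 holds a single C–Br and a single C–B bond.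

Step 6
Reactants: 11 macrocyclic tri-O-methyl ether of the target
Product: 12 CNP0495401.0 (macrocyclic bis(bibenzyl) triol)
Conditions: BBr3 (9 equiv), CH2Cl2, −78 °C to rt; then ice–H2O, work-up under N2
Reagents that add atoms: none
Why: Lewis-acid ether cleavage with BBr3 removes all three methyl groups by bromide attack at CH3, whereas the two diaryl ether linkages offer no sp3 carbon for attack and should survive.

**Compound list**
1 | 3-hydroxy-4,5-dimethoxybenzaldehyde | O=Cc1cc(O)c(OC)c(OC)c1 | starting material
2 | 4-bromophenylboronic acid | OB(O)c1ccc(Br)cc1 | starting material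
3 | 3-(4-bromophenoxy)-4,5-dimethoxybenzaldehyde | O=Cc1cc(OC)c(OC)c(Oc2ccc(Br)cc2)c1 | intermediate
4 | 1-(4-bromophenoxy)-2,3-dimethoxy-5-vinylbenzene | C=Cc1cc(OC)c(OC)c(Oc2ccc(Br)cc2)c1 | intermediate
5 | 2-methoxy-5-vinylphenol | C=Cc1ccc(OC)c(O)c1 | starting material
6 | 3-iodophenylboronic acid | OB(O)c1cccc(I)c1 | starting material
7 | 2-(3-iodophenoxy)-1-methoxy-4-vinylbenzene | C=Cc1ccc(OC)c(Oc2cccc(I)c2)c1 | intermediate
8 | 9-{2-[3-(4-bromophenoxy)-4,5-dimethoxyphenyl]ethyl}-9-borabicyclo[3.3.1]nonane (not isolated) | COc1cc(CCB2C3CCCC2CCC3)cc(Oc2ccc(Br)cc2)c1OC | intermediate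
9 | 1-(4-bromophenoxy)-2,3-dimethoxy-5-{2-[3-(2-methoxy-5-vinylphenoxy)phenyl]ethyl}benzene | C=Cc1ccc(OC)c(Oc2cccc(CCc3cc(OC)c(OC)c(Oc4ccc(Br)cc4)c3)c2)c1 | intermediate
10 | B-alkyl-9-BBN derivative of 9, boron on the terminal carbon of the former vinyl group (not isolated) | COc1ccc(CCB2C3CCCC2CCC3)cc1Oc1cccc(CCc2cc(OC)c(OC)c(Oc3ccc(Br)cc3)c2)c1 | intermediate
11 | macrocyclic tri-O-methyl ether of the target | COc1ccc2cc1Oc1cccc(c1)CCc1cc(OC)c(OC)c(c1)Oc1ccc(cc1)CC2 | intermediate
12 | CNP0495401.0 | Oc1ccc2cc1Oc1cccc(c1)CCc1cc(O)c(O)c(c1)Oc1ccc(cc1)CC2 | target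

Total step count: 6. Longest linear sequence: 5 (steps 1, 2, 4, 5, 6).

**Steps most likely to fail**

1. Step 5. Intermolecular coupling to linear and cyclic oligomers may compete. Protodeboronation and hydrodebromination may also outrun a slow transmetalation at high dilution. The fallback sets out from 9 and comes back at 11. The same ring-D C4–carbon bond is made by an intramolecular Mizoroki–Heck reaction (Pd(OAc)2, P(o-tol)3, K2CO3, n-Bu4NBr, DMF, 100 °C, about 2 mM). The aryl palladium species adds to the terminal vinyl carbon and should give the macrocyclic (E)-stilbene F1. Hydrogenation (H2, Pd/C, EtOAc, rt) then saturates the bridge and gives 11.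

2. Step 4. The discrimination between iodide and bromide may erode, so that the ring-D bromide is drawn into oligomer formation, or Heck insertion may consume the vinyl group of 7. The fallback sets out from 3 and comes back at 9.
   - The B–C bridge is built by olefination instead of cross-coupling. Wittig reaction of 3 with (3-hydroxybenzyl)triphenylphosphonium bromide (KOtBu, 2.2 equiv, THF) should give the stilbene phenol F2 as an E/Z mixture.
   - Diimide reduction (TsNHNH2, NaOAc, THF–H2O, reflux) spares the C–Br bond and should give the bibenzyl phenol F3.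
   - Chan–Lam coupling with (5-formyl-2-methoxyphenyl)boronic acid (Cu(OAc)2, pyridine, O2, CH2Cl2) should give the open-chain aldehyde F4.
   - Wittig methylenation (MePPh3Br, KOtBu, THF) gives 9.

3. Step 3. The electron-rich styrene may oligomerise oxidatively under copper and O2, or protodeboronation of 6 may outrun C–O bond formation. The fallback sets out from 6 and comes back at 7. The vinyl group is kept masked during the copper step. Compound 6 is coupled with isovanillin under the same Chan–Lam protocol to give 3-(3-iodophenoxy)-4-methoxybenzaldehyde F5. Wittig methylenation (MePPh3Br, KOtBu, THF, 0 °C) then gives 7.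

**Further compounds**
F1 | step 5 | macrocyclic (E)-stilbene, tri-O-methyl ether with a CH=CH bridge between rings A and D | O1c2cc(ccc2OC)/C=C/c2ccc(cc2)Oc2cc(CCc3cccc1c3)cc(OC)c2OC
F2 | step 4 | 3-{2-[3-(4-bromophenoxy)-4,5-dimethoxyphenyl]ethenyl}phenol (E/Z mixture) | Oc1cccc(C=Cc2cc(OC)c(OC)c(Oc3ccc(Br)cc3)c2)c1
F3 | step 4 | 3-{2-[3-(4-bromophenoxy)-4,5-dimethoxyphenyl]ethyl}phenol | Oc1cccc(CCc2cc(OC)c(OC)c(Oc3ccc(Br)cc3)c2)c1
F4 | step 4 | 3-(3-{2-[3-(4-bromophenoxy)-4,5-dimethoxyphenyl]ethyl}phenoxy)-4-methoxybenzaldehyde | O=Cc1ccc(OC)c(Oc2cccc(CCc3cc(OC)c(OC)c(Oc4ccc(Br)cc4)c3)c2)c1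
F5 | step 3 | 3-(3-iodophenoxy)-4-methoxybenzaldehyde | O=Cc1ccc(OC)c(Oc2cccc(I)c2)c1
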